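From birch to alder the charge of J rose by a factor of 1.47, but the level where E stops rose by 1.77.

| flask | Q | X | J | remark |
|---|---|---|---|---|
| birch | 1.5 M | 200 mM (held) | 7.5 mM | run made earlier |
| alder | 1.5 M | 200 mM (held) | 11 mM | run made earlier |
| flask | 1.5 M | 200 mM (held) | 15 mM |  |

| birch: time / min | birch: E / % | alder: time / min | alder: E / % |
|---|---|---|---|
| 30.0 | 7.9 | 10.0 | 9.1 |
| 60.0 | 8.2 | 20.0 | 12.4 |
| 90.0 | 7.0 | 50.0 | 13.9 |
| 120 | 7.9 | 120 | 13.6 |

(scatter of a reading: 0.5 percentage points)

1. factor on the rate of making E when 10 % of the Q are converted if J is charged twice over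
2. factor on the rate when 10 % of the Q are converted if J is charged at 80 mM instead

- at the start none of G is dissolved
- steps under discussion: Q + J -> J + L; G + J + L -> J + E; J -> Z; X <-> G
- what has left Q counts as converted, also if it is not yet product

The bench rule says that rate goes with the catalyst charged. A double charge then gives a factor of 2, and 80 mM gives 5.33. But I read the stop in E as J turning into Z, which is catalyst deactivation. Q is lost and J is lost at rates that both go with J, so J cancels. The natural log of Q charged over Q remaining therefore grows in step with the J lost, whatever the charge.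

Your flat readings put birch at 7.75 % and alder at 13.8 %. Each extra mM of J thus bought 0.0171 mM⁻¹ of E. I divide this by the share of Q still there, taken roughly as one minus the mean E, and get 0.0192 mM⁻¹. The toll, the J lost on the way to 10 % conversion, is then 5.49 mM.

The bench rule needs the toll to be small against the charge. It is 36.6 % of the flask's charge but 6.86 % of 80 mM. If L and G stand equal at equal conversion, rate goes with the J remaining. My factors are then 2.58 and 7.83.

The forecast, with a toll near 6 mM, gives 2.6 and 7, saying “I shade both down”, so on the second factor it stands lower than mine.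

The flask gives 2.40 and 6.99.

    Q + J → J + L (k = 0.0509 L mol⁻¹ s⁻¹)
    G + J + L → J + E (k = 2.10 L² mol⁻² s⁻¹)
    J → Z (k = 0.00213 s⁻¹)
    X ⇌ G, rate k4*(csat - [G]) (kL = 0.319 s⁻¹)

It reaches 10 % conversion at 2.72 min, with E forming at 0.0264 M min⁻¹. By then the flask has lost 4.41 mM of J, less than my toll of 5.49 mM. At 80 mM my toll leaves 93.1 % of the catalyst as J; that run shows 94.5 %.

The data are calculated for substances that don't exist; the scatter is artificial.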